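The data were generated by integration from invented constants, noise included.

At early times E already outruns Z: teal shows 11.3% at 5.00 h, against a charge of Z worth 1.33% of its J, so E isn't made one per Z.

| setting | teal | amber | alpha | gamma | delta |
|---|---|---|---|---|---|
| J | 0.075 M | 0.050 M | 0.050 M | 0.050 M | 0.050 M |
| Q | 2.5 equiv | 2.5 equiv | 2.50 equiv | 3.00 equiv | 4.00 equiv |
| Z | 1 mM | 0.50 mM | 1.00 mM | 1.00 mM | 1.00 mM |
| remark | run made earlier | run made earlier |  |  |  |
| time |  |  | 30 h | 30 h | 30 h |

| teal: time / h | teal: E / % | amber: time / h | amber: E / % |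
|---|---|---|---|
| 1.50 | 2.4 | 4.00 | 4.2 |
| 5.00 | 11.3 | 8.00 | 10.6 |
| 8.00 | 18.4 | 10.0 | 13.6 |
| 12.0 | 27.1 | 15.0 | 21.4 |
| 20.0 | 35.8 | 20.0 | 25.1 |

(readings scatter by 0.5 percentage points)

* amount of E at the end, in percent of the J charged, for each flask in turn (alpha, gamma, delta)



I write the balance of Z, the limiting reagent against J and Q in a one-for-one step. In alpha 2.00% is the Z budget, the charge of Z over the charge of J, the share of J that Z can take one for one; amber's is 1.00%.

Amber has alpha's J and Q, so I extend amber and subtract the difference in budget. Its last two stretches of equal length gain 7.8 percentage points and 3.7 points, so the gain falls by half. The two extensions to 30 h are my range for amber: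

straight on: 32.5%
gain times 0.5 each stretch: 27.9%
alpha, their mean less the difference in budget: 29.2%

The weak link is Q, which no run varies alone. Teal has [Q] raised together with [J] and [Z], so its E at 20.0 h against amber's gives, as a reading, no more than an apparent order in [Q] as charged:

order: 0.876
gamma: 34.2%
delta: 44.1%

The forecast gives 58%, 59% and 60%, holding that “Z acts as a saturated catalyst”. My reckoning parts from it: for alpha mine is lower, and mine rises steeply with Q.

The flasks give 30.3%, 37.4% and 49.1%.

    L + Q → D + E (k = 0.880 M⁻¹ h⁻¹)
    L + Z → X (k = 24.0 M⁻¹ h⁻¹)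
    L → G (k = 0.110 h⁻¹)
    J + Q → D + L (k = 0.630 M⁻¹ h⁻¹)

Alpha holds X at 1.98% at 30.0 h, close to its Z budget of 2.00%. Delta, with the same budget, holds 1.97% while its E stands at 49.1%. In gamma the consumption of Z is not the reason for the yield. In gamma the largest single effect is the loss of L to G : without that step E goes from 37.4% to 64.3%.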